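# Proposed total synthesis of kazinol D (23)

## Structural features

Compound 23 is an achiral 1,3-diarylpropane without any stereocentre. Ring A is a resorcinol that carries a 2-methylbut-3-en-2-yl group, ring B is the benzo ring of a 2,2-dimethylchroman, and a saturated three-carbon chain joins ring A to chroman C6. Ring B keeps a single hydrogen at C7 and bears five contiguous substituents, namely the ring oxygen at C8a, a free hydroxyl at C8, the tether at C6, a prenyl group at C5 and the pyran carbon C4 at C4a. The fragile elements are the air-sensitive, electron-rich phenols and the three C5 units, whose alkenes rule out hydrogenation and hydrogenolysis and which under acid can cyclise onto neighbouring hydroxyls, hydrate or migrate. The real difficulty is regiochemical, since five different groups must be ordered on ring B, the reversed prenyl group must reach the correct ortho carbon of ring A, and one aryl–alkyl bond must join two crowded halves without touching the alkenes. The feature that the key step exploits appears when the O1–C2 bond is opened in thought, because C4a and C5 of ring B then carry two arms of the same constitution, CH2–CH=C(CH3)2, whose four inner carbons (chroman C4 and C3 and the first two carbons of the C5 prenyl group) map onto the CH2–CH=CH–CH2 bridge of a 5,8-dihydronaphthalene. One ring alkene can therefore be cut and both ends olefinated identically, and the C8a hydroxyl, which flanks only one arm, later decides which arm becomes the pyran ring.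

## Logic of the disconnections

**23 to 22.** The O1–C2 ether bond of the pyran ring is cut (retro-hydroalkoxylation). This is the only event that tells the two C5 arms of ring B apart, so it is placed last; 22 has one ring fewer and two identical prenyl groups. The forward step must add the C8a hydroxyl across the neighbouring trisubstituted alkene in the Markovnikov sense, under acid mild enough to leave the second prenyl group, the 1,1-dimethylallyl group and the other hydroxyls alone.

**22 to 21.** Four O–Si bonds are cut. All phenols must be masked during the organometallic steps, and one kind of silyl ether on both rings allows a single unmasking. The forward step needs buffered, oxygen-free fluoride cleavage, because 22 contains a free catechol and a free resorcinol.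

**21 to 11 and 20 (20 from 19).** The aryl–CH2 bond between ring B and the end of the tether is cut. This divides the skeleton into halves of similar size at a ring carbon that can be marked early with bromine. The forward step is an sp2–sp3 cross-coupling of a primary alkylzinc with an electron-rich, ortho-substituted aryl bromide, and it must not engage any alkene.

**11 to 8 and two equivalents of 10 (10 from 9).** Both CH=C(CH3)2 double bonds are cut. Because the arms are identical, one reagent builds both and no differentiation is needed; 11 is simplified to 8 and a three-carbon ylide. The forward step must olefinate faster than 8 enolises and closes by aldol reaction, with the bromide and the silyl ethers untouched.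

**8 to 6 (through 7).** The two aldehyde carbons are reconnected as the ring alkene of 6. A fragile dialdehyde becomes a stable bicycle, and the adjacency of the two arms is guaranteed by construction. The forward step must cleave an isolated alkene beside a silyloxy arene and an aryl bromide, and 8 must be used at once.

**6 to 5, 3, 2 and 1.** Two O–Si bonds are removed, then the C2–O bond (traced through 4 to the C2–CHO bond of 3), then the C4–Br bond. The single hydroxyl of 1 directs everything: bromine goes para to it, then the formyl group goes to the only free ortho carbon. The forward steps require bromination that spares the ring alkene, strictly ortho formylation, and a peroxide oxidation that does not epoxidise.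

**19 to 18, 17 and 16.** The C–I bond is traced to a primary alcohol in 18, this to the tris-silyl ether 17, and this to the triol 16. The detour through 17 is accepted because both phenols must be protected before the primary hydroxyl is activated. The forward demand is selective acid cleavage of one alkyl silyl ether beside two aryl silyl ethers.

**16 to 15.** The primary alcohol and the phenol ortho to the chain are reconnected as a lactone, and the other phenol as an ester. In the lactone only one phenolic oxygen is free, so the two resorcinol oxygens need not be told apart. The forward step is one hydride reduction of both acyl groups.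

**15 to 13 (through 14) and 12.** The bond between ring A and the quaternary carbon is cut by a retro-[3,3] shift that leads to 13, whose O–CH2 bond is then cut to reach 12. The sigmatropic shift is the direct way to attach the tertiary terminus ortho to oxygen. The forward step must migrate to the carbon para to the lactone oxygen and not to the carbon between the two oxygens, and 14 must be captured before it reacts further.

## Other disconnections considered

Alternative 1: The cut removes the whole pyran ring in one operation, that is C4a–C4, C4–C3 and C2–O1. In the forward sense 5-bromo-4-chloro-2-methoxyphenol A2, formaldehyde A3 and 2-methylpropene A4 would be heated together. The ortho-quinone methide 5-bromo-4-chloro-2-methoxy-6-methylidenecyclohexa-2,4-dien-1-one A5 would form from A2 and A3 and be trapped by A4 in a [4+2] cycloaddition to give 5-bromo-6-chloro-8-methoxy-2,2-dimethylchroman A1.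
- In its favour: the chroman is made from very simple components before any prenyl group exists, so no discrimination between two prenyl arms and no late acid step is needed. On this point it is better than the chosen plan. The two halogens also programme the order of the later couplings.
- Against it: A2 needs its own regioselective preparation. The condensation of the deactivated A2 with A3 and the gaseous, unactivated A4 calls for a sealed vessel and forcing conditions, and A5 can be lost to phenol–aldehyde oligomerisation. After A1, two different cross-couplings are still required: a prenyl transfer at C5, with its linear-versus-branched question, and an alkyl coupling at a hindered aryl chloride. The methyl ether must then be cleaved at the end beside acid-sensitive alkenes.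
- Comparison: structurally it solves the heterocycle but not the carbon substituents of ring B, whereas the chosen plan does the reverse. Mechanistically both key steps are well understood, but the Wittig step runs at low temperature. In step economy it is at best equal once A2 and the final demethylation are counted, and it needs the same ring A fragment.

Alternative 2: The cut takes ring A apart at two ring bonds. In the forward sense the enolate of 6-[8-(methoxymethoxy)-2,2-dimethyl-5-(3-methylbut-2-en-1-yl)chroman-6-yl]hexan-2-one A8 would add to methyl 3,3-dimethyl-2-methylenepent-4-enoate A7. An intramolecular Claisen condensation would follow to give the cyclohexane-1,3-dione A6 as a diastereomer mixture, to be aromatised later to the resorcinol.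
- In its favour: the quaternary carbon of the 1,1-dimethylallyl group arrives in the small acyclic ester A7, so its position on ring A is unambiguous. This avoids the regiochemical question of the aromatic Claisen step and is better than the chosen plan on that point. The diastereomers of A6 are irrelevant because all converge on aromatisation, so it is equal on stereochemistry.
- Against it: A8 already contains the complete, crowded ring B, so the hardest part of the target is not addressed. The α-branched acceptor A7 is hindered. The ketone must react through its internal α-carbon in the Michael step and through its methyl group in the Claisen step. Oxidising a cyclohexane-1,3-dione to a resorcinol is difficult to reconcile with three alkenes and an electron-rich arene, and acid removal of the acetal comes last.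
- Comparison: structurally it fixes ring A with certainty but leaves ring B to other chemistry, while the chosen plan builds ring B and accepts a regiochemical question on ring A. Mechanistically the tandem Michael–Claisen sequence has two regiochemical demands on one ketone, against two independent and identical olefinations in the chosen plan. In step economy it is linear and long, and the most advanced material passes through the least predictable steps, whereas the chosen plan is convergent and keeps risky chemistry on small fragments.

Alternative 3: The cut removes both carbon substituents of ring B at once: the C6–CH2 bond of the tether and the C5–CH2 bond of the prenyl group. In the forward sense 5-iodo-8-(methoxymethoxy)-2,2-dimethylchroman A10 would be alkylated at C6–H by 1-(3-iodopropyl)-2,4-bis(methoxymethoxy)-5-(2-methylbut-3-en-2-yl)benzene A11. The ipso carbon would then be coupled with 4,4,5,5-tetramethyl-2-(3-methylbut-2-en-1-yl)-1,3,2-dioxaborolane A12, under palladium catalysis with norbornene A13 as mediator, to give the tris(methoxymethyl) ether A9 of 23.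
- In its favour: it is the most convergent plan, since one operation joins the halves and completes ring B on a preformed chroman. It is better than the chosen plan in steps after fragment union and needs no discrimination between prenyl arms. Ortho alkylation by primary alkyl iodides is an established part of this manifold, and C4a provides the required ortho substituent.
- Against it: ending the sequence with an allylic boron reagent such as A12 is not established, and the allyl group can be delivered through either terminus (prenyl or 1,1-dimethylallyl at C5). The terminal alkene of A11 and the alkene of A12 can insert into aryl- or alkylpalladium intermediates, and A13 can stay in the product if the cycle ends before it is extruded. A10 requires a regioselective iodination of its own, and the acetals must be removed with acid at the end. On that last point it is equal to the chosen plan, which also ends with an acid-sensitive operation.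
- Comparison: structurally it installs both carbon substituents of ring B in one step but presupposes the chroman, while the chosen plan builds the substituents first and the heterocycle last. Mechanistically it is a long catalytic cycle with several competing exits, against two well-understood operations in the chosen plan. In step economy it would be shorter if it worked, but the uncertainty sits at the most valuable stage.

Key step: step 6

## Remarks on the chemistry

- Compound 23 has no stereocentre, so no configuration has to be set or preserved. The only stereochemical element in the route is the cis relationship in the transient, racemic diol 7, which is destroyed in the same flask.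
- Atom mapping from 1 through 8 and 11 to ring B of 23, position by position:
  - C1–O of 1 becomes O1/C8a.
  - The oxygen introduced at C2 becomes the C8 hydroxyl.
  - C3–H becomes C7–H.
  - C4–Br becomes the C6 attachment point.
  - The C8 and C5 methylene arms become chroman C4 and the benzylic CH2 of the C5 prenyl group.
- Design points for 8: bromine is introduced before the second oxygen, so each aromatic substitution has one open position. Both oxygens carry the same silyl group, so one fluoride treatment unmasks them later. Compound 8 is made and consumed on the same day without chromatography.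
- Assumption: 12, 7-hydroxychroman-2-one, is taken to be a purchasable compound.

## Steps

Step 1
Reactants: 1 5,8-dihydronaphthalen-1-ol
Product: 2 4-bromo-5,8-dihydronaphthalen-1-ol
Conditions: NBS (1.0 equiv), MeCN, −20 → 0 °C, dark
Reagents that add atoms: N-bromosuccinimide, O=C1CCC(=O)N1Br
Why: Electrophilic aromatic bromination of a phenol; the hydroxyl-activated ring should react far faster than the isolated cis-alkene, and the position para to OH is favoured over the single free ortho position in a polar solvent at low temperature. Working cold and in the dark suppresses radical bromination at the doubly activated CH2 groups.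

Step 2
Reactants: 2 4-bromo-5,8-dihydronaphthalen-1-ol
Product: 3 4-bromo-1-hydroxy-5,8-dihydronaphthalene-2-carbaldehyde
Conditions: MgCl2 (anhydrous), Et3N, (CH2O)n, THF, reflux
Reagents that add atoms: formaldehyde (from paraformaldehyde), C=O
Why: Magnesium-mediated ortho-formylation of phenols (Casnati–Skattebøl reaction): the magnesium phenoxide delivers formaldehyde to the only free ortho carbon, and a second equivalent of formaldehyde oxidises the benzylic alkoxide to the aldehyde by hydride transfer. The weak base should not move the skipped ring alkene into conjugation.

Step 3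
Reactants: 3 4-bromo-1-hydroxy-5,8-dihydronaphthalene-2-carbaldehyde
Product: 5 4-bromo-5,8-dihydronaphthalene-1,2-diol, via formate ester 4 (not isolated)
Conditions: 30% H2O2, NaOH (aq), THF, 0 °C → rt, N2; then aq. HCl
Reagents that add atoms: hydrogen peroxide, OO
Why: Dakin oxidation: hydroperoxide adds to the aldehyde, the electron-rich aryl group migrates to oxygen to give formate 4, and this is saponified in the same flask to the catechol. Alkaline H2O2 does not epoxidise an isolated alkene, and exclusion of air protects the catechol.

Step 4
Reactants: 5 4-bromo-5,8-dihydronaphthalene-1,2-diol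
Product: 6 4-bromo-1,2-bis(tert-butyldimethylsilyloxy)-5,8-dihydronaphthalene
Conditions: TBSCl, imidazole, DMF, rt
Reagents that add atoms: tert-butyldimethylsilyl chloride, CC(C)(C)[Si](C)(C)Cl
Why: Imidazole-promoted silylation of both phenols. Two identical aryl silyl ethers should tolerate periodate, ylide and organozinc conditions and leave later in one fluoride operation.

Step 5
Reactants: 6 4-bromo-1,2-bis(tert-butyldimethylsilyloxy)-5,8-dihydronaphthalene
Product: 8 2,2'-[3-bromo-5,6-bis(tert-butyldimethylsilyloxy)-1,2-phenylene]diacetaldehyde, via cis-diol 7 (not isolated)
Conditions: OsO4 (cat.), NaIO4, 2,6-lutidine, 1,4-dioxane/H2O (3:1), rt; extracted, dried and used at once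
Reagents that add atoms: osmium tetroxide, O=[Os](=O)(=O)=O; sodium periodate, [Na+].[O-]I(=O)(=O)=O
Why: Lemieux–Johnson oxidation: catalytic OsO4 dihydroxylates the only alkene to cis-diol 7, which NaIO4 cleaves to the two aldehydes while regenerating OsO4, with 2,6-lutidine as buffer. The two CH2CHO arms are necessarily on adjacent ring carbons because they come from one ring bond.

Step 6
Reactants: 8 2,2'-[3-bromo-5,6-bis(tert-butyldimethylsilyloxy)-1,2-phenylene]diacetaldehyde; 9 isopropyltriphenylphosphonium iodide
Product: 11 1-bromo-4,5-bis(tert-butyldimethylsilyloxy)-2,3-bis(3-methylbut-2-en-1-yl)benzene, via isopropylidene(triphenyl)phosphorane 10 (not isolated)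
Conditions: 9 (3.0 equiv), KN(SiMe3)2 (2.9 equiv), THF, 0 °C; then 8 in THF added dropwise at −78 °C; −78 → 0 °C
Reagents that add atoms: none
Why: KN(SiMe3)2 in slight deficiency converts 9 into the non-stabilised ylide 10 without leaving free base and without any alkyllithium that could exchange the aryl bromide. Each arylacetaldehyde carbonyl of 8 undergoes [2+2] addition of 10 to an oxaphosphetane, which collapses to the CH=C(CH3)2 alkene and Ph3PO; this is a Wittig olefination, and the closest known reaction type is the isopropylidenation of arylacetaldehydes to prenylarenes. The two aldehydes react independently and in either order, so the mono-olefinated aldehydes are only transient. No ring is closed and no stereocentre is formed, and because each new alkene terminus carries two methyl groups there is no E/Z question. The selectivity needed is carbonyl addition over α-deprotonation and intramolecular aldol closure; slow addition of 8 to an excess of lithium-free ylide at −78 °C should secure it, since each aldehyde then meets ylide and not enolate. Regiochemistry needs no control, because the arms stem from one ring alkene and become distinguishable only later through the neighbouring oxygen. The aryl bromide and the aryl silyl ethers should be inert to the ylide at these temperatures.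

Step 7
Reactants: 12 7-hydroxychroman-2-one
Product: 13 7-[(3-methylbut-2-en-1-yl)oxy]chroman-2-one
Conditions: 3-methylbut-2-en-1-ol, PPh3, DIAD, THF, 0 °C → rt
Reagents that add atoms: 3-methylbut-2-en-1-ol, CC(C)=CCO
Why: Mitsunobu etherification at the CH2 terminus of the primary allylic alcohol. The lactone ties up the other phenolic oxygen so only O7 can be alkylated, and the neutral conditions avoid phenoxide-induced opening of the aryl ester.

Step 8
Reactants: 13 7-[(3-methylbut-2-en-1-yl)oxy]chroman-2-one
Product: 15 6-(2-methylbut-3-en-2-yl)-2-oxochroman-7-yl butanoate, via free phenol 14 (not isolated)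
Conditions: butanoic anhydride, PhNEt2, 185 °C, Ar
Reagents that add atoms: butanoic anhydride, CCCC(=O)OC(=O)CCC
Why: Aromatic Claisen rearrangement ([3,3]-sigmatropic shift) of an aryl prenyl ether, which delivers the allyl unit inverted, with its quaternary carbon on the ring; C6, para to the ring oxygen and flanked by a hydrogen, should be preferred over C8, which lies between the two oxygens. Phenol 14 is acylated as it forms, which blocks the hydrogen-transfer (abnormal Claisen) and cyclisation pathways of free ortho-(1,1-dimethylallyl)phenols and prevents phenol–lactone transacylation.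

Step 9
Reactants: 15 6-(2-methylbut-3-en-2-yl)-2-oxochroman-7-yl butanoate
Product: 16 4-(3-hydroxypropyl)-6-(2-methylbut-3-en-2-yl)benzene-1,3-diol
Conditions: LiAlH4, THF, 0 °C → rt; aq. KNaC4H4O6 work-up
Reagents that add atoms: none
Why: Hydride reduction opens the lactone to the primary alcohol and phenol and cleaves the aryl butanoate in one operation. The terminal alkene is inert to LiAlH4.

Step 10
Reactants: 16 4-(3-hydroxypropyl)-6-(2-methylbut-3-en-2-yl)benzene-1,3-diol
Product: 17 tert-butyl{3-[2,4-bis(tert-butyldimethylsilyloxy)-5-(2-methylbut-3-en-2-yl)phenyl]propoxy}dimethylsilane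
Conditions: TBSOTf, 2,6-lutidine, CH2Cl2, 0 °C → rt
Reagents that add atoms: tert-butyldimethylsilyl trifluoromethanesulfonate, CC(C)(C)[Si](C)(C)OS(=O)(=O)C(F)(F)F
Why: Silylation with the triflate should protect all three hydroxyls, including the hindered phenol next to the quaternary carbon.

Step 11
Reactants: 17 tert-butyl{3-[2,4-bis(tert-butyldimethylsilyloxy)-5-(2-methylbut-3-en-2-yl)phenyl]propoxy}dimethylsilane
Product: 18 3-[2,4-bis(tert-butyldimethylsilyloxy)-5-(2-methylbut-3-en-2-yl)phenyl]propan-1-ol
Conditions: CSA (cat.), MeOH/CH2Cl2 (1:1), 0 °C
Reagents that add atoms: none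
Why: Acid-catalysed methanolysis selects the primary alkyl silyl ether, because aryl silyl ethers are markedly more stable to acid. The acid is too weak and too cold to protonate the terminal alkene.

Step 12
Reactants: 18 3-[2,4-bis(tert-butyldimethylsilyloxy)-5-(2-methylbut-3-en-2-yl)phenyl]propan-1-ol
Product: 19 1-(3-iodopropyl)-2,4-bis(tert-butyldimethylsilyloxy)-5-(2-methylbut-3-en-2-yl)benzene
Conditions: I2, PPh3, imidazole, CH2Cl2, 0 °C → rt
Reagents that add atoms: iodine, II
Why: Appel-type iodination: the alcohol is activated as an alkoxyphosphonium ion and displaced by iodide in an SN2 step at the primary carbon. Premixed PPh3/I2 should not iodinate the silylated arene or add to the alkene.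

Step 13
Reactants: 19 1-(3-iodopropyl)-2,4-bis(tert-butyldimethylsilyloxy)-5-(2-methylbut-3-en-2-yl)benzene; 11 1-bromo-4,5-bis(tert-butyldimethylsilyloxy)-2,3-bis(3-methylbut-2-en-1-yl)benzene
Product: 21 1-{3-[2,4-bis(tert-butyldimethylsilyloxy)-5-(2-methylbut-3-en-2-yl)phenyl]propyl}-4,5-bis(tert-butyldimethylsilyloxy)-2,3-bis(3-methylbut-2-en-1-yl)benzene, via alkylzinc iodide 20 (not isolated)
Conditions: Zn dust (activated with Me3SiCl/BrCH2CH2Br), LiCl, THF, 40 °C; then 11, Pd(OAc)2 (cat.), SPhos, THF, 25 → 50 °C
Reagents that add atoms: none
Why: Negishi cross-coupling: zinc inserts into the primary C–I bond to give 20, which transmetalates to the arylpalladium bromide formed by oxidative addition of zerovalent palladium into 11, and reductive elimination forms the aryl–CH2 bond. The bulky, electron-rich biarylphosphine is chosen for the electron-rich, ortho-substituted bromide; primary alkylzinc reagents tolerate aryl silyl ethers, and the hindered alkenes are poor partners for insertion.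

Step 14
Reactants: 21 1-{3-[2,4-bis(tert-butyldimethylsilyloxy)-5-(2-methylbut-3-en-2-yl)phenyl]propyl}-4,5-bis(tert-butyldimethylsilyloxy)-2,3-bis(3-methylbut-2-en-1-yl)benzene
Product: 22 4-{3-[4,5-dihydroxy-2,3-bis(3-methylbut-2-en-1-yl)phenyl]propyl}-6-(2-methylbut-3-en-2-yl)benzene-1,3-diol
Conditions: Bu4NF, AcOH, THF, 0 °C, Ar
Reagents that add atoms: none
Why: Fluoride should cleave all four aryl silyl ethers through pentacoordinate silicon. Buffering with acetic acid keeps the phenols protonated and air is excluded, so the catechol should not be oxidised; the alkenes are unaffected.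

Step 15
Reactants: 22 4-{3-[4,5-dihydroxy-2,3-bis(3-methylbut-2-en-1-yl)phenyl]propyl}-6-(2-methylbut-3-en-2-yl)benzene-1,3-diol
Product: 23 kazinol D, 4-{3-[8-hydroxy-2,2-dimethyl-5-(3-methylbut-2-en-1-yl)chroman-6-yl]propyl}-6-(2-methylbut-3-en-2-yl)benzene-1,3-diol
Conditions: Amberlyst 15 (H+ form), CH2Cl2 (high dilution), 0 °C → rt, Ar; filtered at full conversion
Reagents that add atoms: none
Why: Acid-catalysed intramolecular hydroalkoxylation (Markovnikov, 6-endo-trig): protonation of a prenyl group gives a tertiary cation, and only the arm next to a hydroxyl is captured to form the six-membered ether. The second prenyl group has no neighbouring hydroxyl and should revert to the trisubstituted alkene, and the 1,1-dimethylallyl group would need a secondary cation; the new ring carbon bears two methyl groups, so no stereocentre arises.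

## Compound list

1 | 5,8-dihydronaphthalen-1-ol | Oc1cccc2c1CC=CC2 | starting material
2 | 4-bromo-5,8-dihydronaphthalen-1-ol | Oc1ccc(Br)c2c1CC=CC2 | intermediate
3 | 4-bromo-1-hydroxy-5,8-dihydronaphthalene-2-carbaldehyde | O=Cc1cc(Br)c2c(c1O)CC=CC2 | intermediate
4 | 4-bromo-1-hydroxy-5,8-dihydronaphthalen-2-yl formate | O=COc1cc(Br)c2c(c1O)CC=CC2 | intermediate (not isolated)
5 | 4-bromo-5,8-dihydronaphthalene-1,2-diol | Oc1cc(Br)c2c(c1O)CC=CC2 | intermediate
6 | 4-bromo-1,2-bis(tert-butyldimethylsilyloxy)-5,8-dihydronaphthalene | CC(C)(C)[Si](C)(C)Oc1cc(Br)c2c(c1O[Si](C)(C)C(C)(C)C)CC=CC2 | intermediate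
7 | cis-5-bromo-7,8-bis(tert-butyldimethylsilyloxy)-1,2,3,4-tetrahydronaphthalene-2,3-diol (racemic, relative configuration shown) | O[C@@H]1Cc2c(Br)cc(O[Si](C)(C)C(C)(C)C)c(O[Si](C)(C)C(C)(C)C)c2C[C@@H]1O | intermediate (not isolated)
8 | 2,2'-[3-bromo-5,6-bis(tert-butyldimethylsilyloxy)-1,2-phenylene]diacetaldehyde | O=CCc1c(CC=O)c(Br)cc(O[Si](C)(C)C(C)(C)C)c1O[Si](C)(C)C(C)(C)C | intermediate
9 | isopropyltriphenylphosphonium iodide | CC(C)[P+](c1ccccc1)(c1ccccc1)c1ccccc1.[I-] | starting material
10 | isopropylidene(triphenyl)phosphorane | CC(C)=P(c1ccccc1)(c1ccccc1)c1ccccc1 | intermediate (not isolated)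
11 | 1-bromo-4,5-bis(tert-butyldimethylsilyloxy)-2,3-bis(3-methylbut-2-en-1-yl)benzene | CC(C)=CCc1c(CC=C(C)C)c(Br)cc(O[Si](C)(C)C(C)(C)C)c1O[Si](C)(C)C(C)(C)C | intermediate
12 | 7-hydroxychroman-2-one | O=C1CCc2ccc(O)cc2O1 | starting material
13 | 7-[(3-methylbut-2-en-1-yl)oxy]chroman-2-one | CC(C)=CCOc1ccc2CCC(=O)Oc2c1 | intermediate
14 | 7-hydroxy-6-(2-methylbut-3-en-2-yl)chroman-2-one | C=CC(C)(C)c1cc2CCC(=O)Oc2cc1O | intermediate (not isolated)
15 | 6-(2-methylbut-3-en-2-yl)-2-oxochroman-7-yl butanoate | CCCC(=O)Oc1cc2OC(=O)CCc2cc1C(C)(C)C=C | intermediate
16 | 4-(3-hydroxypropyl)-6-(2-methylbut-3-en-2-yl)benzene-1,3-diol | C=CC(C)(C)c1cc(CCCO)c(O)cc1O | intermediate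
17 | tert-butyl{3-[2,4-bis(tert-butyldimethylsilyloxy)-5-(2-methylbut-3-en-2-yl)phenyl]propoxy}dimethylsilane | C=CC(C)(C)c1cc(CCCO[Si](C)(C)C(C)(C)C)c(O[Si](C)(C)C(C)(C)C)cc1O[Si](C)(C)C(C)(C)C | intermediate
18 | 3-[2,4-bis(tert-butyldimethylsilyloxy)-5-(2-methylbut-3-en-2-yl)phenyl]propan-1-ol | C=CC(C)(C)c1cc(CCCO)c(O[Si](C)(C)C(C)(C)C)cc1O[Si](C)(C)C(C)(C)C | intermediate
19 | 1-(3-iodopropyl)-2,4-bis(tert-butyldimethylsilyloxy)-5-(2-methylbut-3-en-2-yl)benzene | C=CC(C)(C)c1cc(CCCI)c(O[Si](C)(C)C(C)(C)C)cc1O[Si](C)(C)C(C)(C)C | intermediate
20 | {3-[2,4-bis(tert-butyldimethylsilyloxy)-5-(2-methylbut-3-en-2-yl)phenyl]propyl}zinc iodide | C=CC(C)(C)c1cc(CCC[Zn]I)c(O[Si](C)(C)C(C)(C)C)cc1O[Si](C)(C)C(C)(C)C | intermediate (not isolated)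
21 | 1-{3-[2,4-bis(tert-butyldimethylsilyloxy)-5-(2-methylbut-3-en-2-yl)phenyl]propyl}-4,5-bis(tert-butyldimethylsilyloxy)-2,3-bis(3-methylbut-2-en-1-yl)benzene | C=CC(C)(C)c1cc(CCCc2cc(O[Si](C)(C)C(C)(C)C)c(O[Si](C)(C)C(C)(C)C)c(CC=C(C)C)c2CC=C(C)C)c(O[Si](C)(C)C(C)(C)C)cc1O[Si](C)(C)C(C)(C)C | intermediate
22 | 4-{3-[4,5-dihydroxy-2,3-bis(3-methylbut-2-en-1-yl)phenyl]propyl}-6-(2-methylbut-3-en-2-yl)benzene-1,3-diol | C=CC(C)(C)c1cc(CCCc2cc(O)c(O)c(CC=C(C)C)c2CC=C(C)C)c(O)cc1O | intermediate
23 | kazinol D, 4-{3-[8-hydroxy-2,2-dimethyl-5-(3-methylbut-2-en-1-yl)chroman-6-yl]propyl}-6-(2-methylbut-3-en-2-yl)benzene-1,3-diol | C=CC(C)(C)c1cc(CCCc2cc(O)c3c(c2CC=C(C)C)CCC(C)(C)O3)c(O)cc1O | target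

## Step count and least certain steps

Total step count: 15.
Longest linear sequence: 9 steps (steps 1–6 and 13–15 from 1; equally steps 7–15 from 12).

**Step 6 (key step).** Enolisation of the arylacetaldehyde groups by the basic, hindered ylide, followed by intramolecular aldol condensation between the two neighbouring arms, may outrun carbonyl addition, because the α-hydrogens are both benzylic and α to a carbonyl. The fallback reverses the polarity of the olefination so that no enolisable aldehyde is exposed to a basic ylide. It sets out from 8, which is reduced as soon as it is formed with NaBH4 in MeOH to 2,2'-[3-bromo-5,6-bis(tert-butyldimethylsilyloxy)-1,2-phenylene]diethanol F1. Treatment with I2, PPh3 and imidazole should give 1-bromo-4,5-bis(tert-butyldimethylsilyloxy)-2,3-bis(2-iodoethyl)benzene F2, and heating with PPh3 in MeCN should give {[3-bromo-5,6-bis(tert-butyldimethylsilyloxy)-1,2-phenylene]di(ethane-2,1-diyl)}bis(triphenylphosphonium) diiodide F3. Double deprotonation with KN(SiMe3)2 and Wittig reaction with excess acetone should form the same two CH=C(CH3)2 bonds and return to the route at 11.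

**Step 5.** Aldol self-condensation or over-oxidation of the dialdehyde during the aqueous, one-pot cleavage and its work-up may erode the material before it reaches the ylide. The fallback separates dihydroxylation from glycol cleavage and moves the cleavage into an anhydrous medium. It sets out from 6, which is dihydroxylated with catalytic OsO4 and N-methylmorpholine N-oxide; the diol 7 is isolated and stored. It is then cleaved with Pb(OAc)4 in anhydrous CH2Cl2 at −20 °C (Criegee cleavage), and the filtered solution is transferred directly into the ylide, returning to the route at 8. This fallback makes no compound outside the compound list and is entered as F0.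

**Step 8.** The sigmatropic shift may go with poor regioselectivity, partly to the carbon between the two oxygens, and the aryl ester may undergo transacylation at 185 °C. The fallback removes the lactone first and uses a bulky silyl ether as the steering group. It sets out from 13, which is reduced with LiAlH4 to 2-(3-hydroxypropyl)-5-[(3-methylbut-2-en-1-yl)oxy]phenol F4. Silylation with TBSCl and imidazole should give tert-butyl{3-[2-(tert-butyldimethylsilyloxy)-4-(3-methylbut-2-en-1-yloxy)phenyl]propoxy}dimethylsilane F5. Claisen rearrangement in PhNEt2 at the lowest effective temperature should then occur away from the silyloxy-flanked carbon to give 5-(tert-butyldimethylsilyloxy)-4-[3-(tert-butyldimethylsilyloxy)propyl]-2-(2-methylbut-3-en-2-yl)phenol F6. Silylation with TBSOTf and 2,6-lutidine returns to the route at 17.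

**Step 13.** Slow oxidative addition into the electron-rich, ortho-substituted bromide and slow transmetalation may allow protonolysis or homocoupling of the alkylzinc, and zinc insertion into the iodide may be incomplete. The fallback changes the nucleophile from zinc to boron (B-alkyl Suzuki–Miyaura coupling). It sets out from 19, which is treated with tert-butyllithium (2 equiv) in Et2O at −78 °C and then with B-methoxy-9-borabicyclo[3.3.1]nonane to give lithium {3-[2,4-bis(tert-butyldimethylsilyloxy)-5-(2-methylbut-3-en-2-yl)phenyl]propyl}(methoxy)-9-borabicyclo[3.3.1]nonan-9-uide F7. Addition of 11, PdCl2(dppf) and aqueous K3PO4 in DMF should return to the route at 21.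

**Step 15.** Chemoselectivity may be poor: reversible protonation of the second prenyl group, protonation of the 1,1-dimethylallyl group next to a ring A hydroxyl, or intermolecular alkylation of the nucleophilic resorcinol may compete with closure of the pyran ring. The fallback closes the chroman before ring A is attached. It sets out from 11, which is desilylated with Bu4NF and AcOH to 5-bromo-3,4-bis(3-methylbut-2-en-1-yl)benzene-1,2-diol F8. Cyclisation with Amberlyst 15 in CH2Cl2 should give 6-bromo-2,2-dimethyl-5-(3-methylbut-2-en-1-yl)chroman-8-ol F9, and silylation with TBSCl and imidazole should give [6-bromo-2,2-dimethyl-5-(3-methylbut-2-en-1-yl)chroman-8-yl]oxy(tert-butyl)dimethylsilane F10. Negishi coupling of F10 with 20 under the conditions of step 13 should give the tris(tert-butyldimethylsilyl) ether of kazinol D F11. Buffered fluoride desilylation then returns to the route at 23.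

## Further compounds

F1 | step 6 | 2,2'-[3-bromo-5,6-bis(tert-butyldimethylsilyloxy)-1,2-phenylene]diethanol | OCCc1c(CCO)c(Br)cc(O[Si](C)(C)C(C)(C)C)c1O[Si](C)(C)C(C)(C)C
F2 | step 6 | 1-bromo-4,5-bis(tert-butyldimethylsilyloxy)-2,3-bis(2-iodoethyl)benzene | ICCc1c(CCI)c(Br)cc(O[Si](C)(C)C(C)(C)C)c1O[Si](C)(C)C(C)(C)C
F3 | step 6 | {[3-bromo-5,6-bis(tert-butyldimethylsilyloxy)-1,2-phenylene]di(ethane-2,1-diyl)}bis(triphenylphosphonium) diiodide | [I-].[I-].Brc1cc(O[Si](C)(C)C(C)(C)C)c(O[Si](C)(C)C(C)(C)C)c(CC[P+](c2ccccc2)(c2ccccc2)c2ccccc2)c1CC[P+](c3ccccc3)(c3ccccc3)c3ccccc3
F0 | step 5 | none | none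
F4 | step 8 | 2-(3-hydroxypropyl)-5-[(3-methylbut-2-en-1-yl)oxy]phenol | CC(C)=CCOc1ccc(CCCO)c(O)c1
F5 | step 8 | tert-butyl{3-[2-(tert-butyldimethylsilyloxy)-4-(3-methylbut-2-en-1-yloxy)phenyl]propoxy}dimethylsilane | CC(C)=CCOc1ccc(CCCO[Si](C)(C)C(C)(C)C)c(O[Si](C)(C)C(C)(C)C)c1
F6 | step 8 | 5-(tert-butyldimethylsilyloxy)-4-[3-(tert-butyldimethylsilyloxy)propyl]-2-(2-methylbut-3-en-2-yl)phenol | C=CC(C)(C)c1cc(CCCO[Si](C)(C)C(C)(C)C)c(O[Si](C)(C)C(C)(C)C)cc1O
F7 | step 13 | lithium {3-[2,4-bis(tert-butyldimethylsilyloxy)-5-(2-methylbut-3-en-2-yl)phenyl]propyl}(methoxy)-9-borabicyclo[3.3.1]nonan-9-uide | [Li+].CO[B-]1(CCCc2cc(C(C)(C)C=C)c(O[Si](C)(C)C(C)(C)C)cc2O[Si](C)(C)C(C)(C)C)C2CCCC1CCC2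
F8 | step 15 | 5-bromo-3,4-bis(3-methylbut-2-en-1-yl)benzene-1,2-diol | CC(C)=CCc1c(CC=C(C)C)c(Br)cc(O)c1O
F9 | step 15 | 6-bromo-2,2-dimethyl-5-(3-methylbut-2-en-1-yl)chroman-8-ol | CC(C)=CCc1c(Br)cc(O)c2OC(C)(C)CCc12
F10 | step 15 | [6-bromo-2,2-dimethyl-5-(3-methylbut-2-en-1-yl)chroman-8-yl]oxy(tert-butyl)dimethylsilane | CC(C)=CCc1c(Br)cc(O[Si](C)(C)C(C)(C)C)c2OC(C)(C)CCc12
F11 | step 15 | tris(tert-butyldimethylsilyl) ether of kazinol D | C=CC(C)(C)c1cc(CCCc2cc(O[Si](C)(C)C(C)(C)C)c3OC(C)(C)CCc3c2CC=C(C)C)c(O[Si](C)(C)C(C)(C)C)cc1O[Si](C)(C)C(C)(C)C
A1 | alternative 1 | 5-bromo-6-chloro-8-methoxy-2,2-dimethylchroman | COc1cc(Cl)c(Br)c2CCC(C)(C)Oc12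
A2 | alternative 1 | 5-bromo-4-chloro-2-methoxyphenol | COc1cc(Cl)c(Br)cc1O
A3 | alternative 1 | formaldehyde | C=O
A4 | alternative 1 | 2-methylpropene | CC(C)=C
A5 | alternative 1 | 5-bromo-4-chloro-2-methoxy-6-methylidenecyclohexa-2,4-dien-1-one | C=C1C(Br)=C(Cl)C=C(OC)C1=O
A6 | alternative 2 | 4-(2-methylbut-3-en-2-yl)-6-{3-[8-(methoxymethoxy)-2,2-dimethyl-5-(3-methylbut-2-en-1-yl)chroman-6-yl]propyl}cyclohexane-1,3-dione (diastereomer mixture) | C=CC(C)(C)C1CC(CCCc2cc(OCOC)c3OC(C)(C)CCc3c2CC=C(C)C)C(=O)CC1=O
A7 | alternative 2 | methyl 3,3-dimethyl-2-methylenepent-4-enoate | C=CC(C)(C)C(=C)C(=O)OC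
A8 | alternative 2 | 6-[8-(methoxymethoxy)-2,2-dimethyl-5-(3-methylbut-2-en-1-yl)chroman-6-yl]hexan-2-one | CC(=O)CCCCc1cc(OCOC)c2OC(C)(C)CCc2c1CC=C(C)C
A9 | alternative 3 | tris(methoxymethyl) ether of kazinol D | CC(C)=CCc1c(CCCc2cc(C(C)(C)C=C)c(OCOC)cc2OCOC)cc(OCOC)c2OC(C)(C)CCc12
A10 | alternative 3 | 5-iodo-8-(methoxymethoxy)-2,2-dimethylchroman | COCOc1ccc(I)c2CCC(C)(C)Oc12
A11 | alternative 3 | 1-(3-iodopropyl)-2,4-bis(methoxymethoxy)-5-(2-methylbut-3-en-2-yl)benzene | C=CC(C)(C)c1cc(CCCI)c(OCOC)cc1OCOC
A12 | alternative 3 | 4,4,5,5-tetramethyl-2-(3-methylbut-2-en-1-yl)-1,3,2-dioxaborolane | CC(C)=CCB1OC(C)(C)C(C)(C)O1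
A13 | alternative 3 | norbornene (bicyclo[2.2.1]hept-2-ene) | C1=CC2CCC1C2
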